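Drimane numbering is used: ring A = C1–C5 and C10, ring B = C5–C10, C11 = the OCH2 carbon, C12 = the exocyclic CH2.
Enabling feature: in ring B the quaternary C10 (CH3 and the C1 chain) adjoins C9 (bearing C11), and C9 adjoins the sp2 carbon C8. Ring B is therefore a masked 2,3,3-trisubstituted cyclohexanone, and its C10–CH3 and C9–C11 bonds can be made in one flask from a β-substituted enone.
Cuts, in retrosynthetic order: C11–O(aryl); C8=C12; C4–C5 (ring A, epoxide opened by the C5 end of a C8 dienol ether); C6=C7; then C9–C11 and C10–CH3 together; last C10–C1.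
Forward: ring B is bought, the C1–C4 arm is attached, the three-component step loads C10 and C9, ring A closes, and the coumarin is joined at the end.
Stereochemistry: C10 comes from the chiral copper–carbene catalyst. C9 comes from formaldehyde capture anti to the arm, followed by separation of epimers. C3 comes from a reagent-controlled Shi epoxidation. C5 comes from α-face reprotonation of the bicyclic dienol ether, because the ring closure is geometrically bound to give the cis-decalin first.

Key step: step 2

Remark: L* is 1-mesityl-3-[(2S)-1-hydroxy-3,3-dimethylbutan-2-yl]-4,5-dihydroimidazolium hexafluorophosphate, assumed to direct methyl to the Si face of C10 (its enantiomer is taken if the sense proves opposite); the L-fructose-derived Shi ketone is chosen because the D-series ketone gives (R)-epoxides from prenyl termini.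

Step 1
Reactants: 1 5-bromo-2-methylpent-2-ene; 2 3-ethoxycyclohex-2-enone
Product: 5 3-(4-methylpent-3-enyl)cyclohex-2-enone, via Grignard reagent 3 (not isolated), via magnesium alkoxide 4 (not isolated)
Conditions: Mg, THF, 40 °C; then 2, THF, 0 °C → rt; then 1 M aq HCl, rt
Reagents that add atoms: water, O
Why: Stork–Danheiser sequence, in which 1,2-addition of the Grignard reagent to the vinylogous ester and acid-induced loss of ethanol transpose the carbonyl group and leave the arm on the β-carbon (future C10); no stereocentre is formed.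

Step 2
Reactants: 5 3-(4-methylpent-3-enyl)cyclohex-2-enone; 6 methylmagnesium bromide; 7 formaldehyde
Product: 9 (2S,3R)-2-(hydroxymethyl)-3-methyl-3-(4-methylpent-3-enyl)cyclohexanone, via magnesium enolate 8 (not isolated)
Conditions: Cu(OTf)2 (3 mol %), L* (4 mol %), 6 (1.3 equiv, slow addition), Et2O, −30 °C; then gaseous 7 (cracked paraformaldehyde), −78 → −30 °C; aq NH4Cl; chromatography
Reagents that add atoms: none
Why: Excess 6 deprotonates the imidazolinium salt and its hydroxyl group and reduces Cu(OTf)2 to monovalent copper, giving a chelating alkoxy-carbene methylcuprate that π-binds C9=C10 of 5, adds oxidatively at C10 to a trivalent-copper σ-alkyl and eliminates reductively to make C10–CH3, leaving the regiodefined bromomagnesium enolate 8. Monomeric 7 then reacts at C9 of 8 through a closed, magnesium-bridged aldol transition state faster than the enolate can exchange protons, which makes C9–C11; the step closes no ring. The closest known reaction type is the copper/N-heterocyclic-carbene-catalysed asymmetric conjugate addition of Grignard reagents to 3-substituted cyclohexenones followed by aldehyde capture of the magnesium enolate. C10 is controlled by the ligand, whose mesityl wall and alkoxide anchor should leave only the Si face of C10 open to methyl transfer, giving (3R) in 9. C9 is controlled by the substrate, formaldehyde entering axially and anti to the C10 substituent that stands pseudoaxial in the half-chair enolate, preferably the longer arm, but because CH3 and CH2R differ little this bias is expected to be modest and the C9 epimers are parted by chromatography at this early, inexpensive stage. The step needs 1,4- over 1,2-addition (secured by the copper catalyst in Et2O with slow addition of 6) and single hydroxymethylation without dehydration (secured by low temperature, short contact time and the buffered NH4Cl quench).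

Step 3
Reactants: 9 (2S,3R)-2-(hydroxymethyl)-3-methyl-3-(4-methylpent-3-enyl)cyclohexanone
Product: 10 (2S,3R)-2-[(tert-butyldiphenylsilyloxy)methyl]-3-methyl-3-(4-methylpent-3-enyl)cyclohexanone
Conditions: TBDPSCl, imidazole, CH2Cl2, 0 °C → rt
Reagents that add atoms: tert-butyl(chloro)diphenylsilane (TBDPSCl), CC(C)(C)[Si](Cl)(c1ccccc1)c1ccccc1
Why: Standard imidazole-promoted silylation of a primary alcohol, in which the bulky, acid-tolerant silyl ether blocks retro-aldol cleavage and is a poor leaving group for β-elimination, while the near-neutral medium leaves C9 untouched.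

Step 4
Reactants: 10 (2S,3R)-2-[(tert-butyldiphenylsilyloxy)methyl]-3-methyl-3-(4-methylpent-3-enyl)cyclohexanone
Product: 12 (5S,6S)-6-[(tert-butyldiphenylsilyloxy)methyl]-5-methyl-5-(4-methylpent-3-enyl)cyclohex-2-enone, via trimethylsilyl enol ether 11 (not isolated)
Conditions: LiN(iPr)2, Me3SiCl, THF, −78 °C; solvent exchange; Pd(OAc)2 (1.05 equiv), MeCN, rt
Reagents that add atoms: none
Why: Saegusa–Ito oxidation, in which the amide base removes an unhindered C7 proton rather than the tertiary C9–H next to the quaternary C10, and divalent palladium converts the kinetic silyl enol ether into the C6=C7 enone by β-hydride elimination without touching C9 or C10.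

Step 5
Reactants: 12 (5S,6S)-6-[(tert-butyldiphenylsilyloxy)methyl]-5-methyl-5-(4-methylpent-3-enyl)cyclohex-2-enone
Product: 13 (5S,6S)-6-[(tert-butyldiphenylsilyloxy)methyl]-5-{2-[(2S)-3,3-dimethyloxiran-2-yl]ethyl}-5-methylcyclohex-2-enone
Conditions: L-fructose-derived Shi ketone (30 mol %), KHSO5 (as 2KHSO5·KHSO4·K2SO4), K2CO3, Bu4NHSO4, Na2B4O7 buffer, MeCN–CH2(OMe)2–H2O, 0 °C
Reagents that add atoms: potassium peroxymonosulfate, [K+].[O-]S(=O)(=O)OO
Why: Shi epoxidation, in which the electrophilic chiral dioxirane oxidises only the electron-rich trisubstituted C3=C4 alkene and not the enone, and the spiro transition state of the L-series ketone delivers oxygen to the face that makes C3 (S), the later 3β-oxygen.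

Step 6
Reactants: 13 (5S,6S)-6-[(tert-butyldiphenylsilyloxy)methyl]-5-{2-[(2S)-3,3-dimethyloxiran-2-yl]ethyl}-5-methylcyclohex-2-enone
Product: 14 linear C8-O-TBS dienol ether of 13 (C5=C6 and C7=C8; C3, C9 and C10 unchanged)
Conditions: TBSOTf (1.2 equiv), Et3N (2.5 equiv), CH2Cl2, −78 → −30 °C; cold aq NaHCO3
Reagents that add atoms: tert-butyldimethylsilyl triflate (TBSOTf), CC(C)(C)[Si](C)(C)OS(=O)(=O)C(F)(F)F
Why: Soft enolisation of an enone to its 1-silyloxy-1,3-diene, in which the O-silylated enone should lose a C5 proton because the only alternative, the tertiary C9–H wedged between C10 and C11, would give a tetrasubstituted enol ether with severe allylic strain, while the excess amine keeps the silyl triflate from opening the epoxide at low temperature.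

Step 7
Reactants: 14 linear C8-O-TBS dienol ether of 13
Product: 15 (3S,5S,9S,10S)-3-(tert-butyldimethylsilyloxy)-11-(tert-butyldiphenylsilyloxy)-12-nordrim-6-en-8-one (5β-H cis-decalin)
Conditions: TBSOTf (0.3 equiv), 2,6-di-tert-butyl-4-methylpyridine (0.5 equiv), CH2Cl2, −78 °C; aq NaHCO3
Reagents that add atoms: none
Why: Proposed new method: TBSOTf silylates the epoxide oxygen, the C4–O bond ionises at the tertiary carbon and the γ-terminus C5 of the dienol silyl ether captures C4 (6-endo at the epoxide, 6-exo at C5=C6; attack through C7 would need a bridged eight-membered ring), after which the silyloxocarbenium ion hands its TBS group to the next epoxide, so that the process is a silyl-relayed isomerisation that leaves the C3–O bond, and hence (S)-C3, intact; the closest known reaction types are the silyl-triflate- or MeAlCl2-promoted epoxide-opening carbocyclisation ended by a simple enol silyl ether and the vinylogous Mukaiyama reaction; since C5 is an endocyclic sp2 carbon next to the carbon that carries the tether, C4 can reach it only on the face where C1 stands, so H-5 should emerge cis to the C10 methyl (5β-H) and is corrected in step 8.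

Step 8
Reactants: 15 (3S,5S,9S,10S)-3-(tert-butyldimethylsilyloxy)-11-(tert-butyldiphenylsilyloxy)-12-nordrim-6-en-8-one
Product: 17 (3S,5R,9S,10S)-3-(tert-butyldimethylsilyloxy)-11-(tert-butyldiphenylsilyloxy)-12-nordrim-6-en-8-one (5α-H trans-decalin), via trimethylsilyl dienol ether 16 (not isolated)
Conditions: Me3SiOTf, Et3N, CH2Cl2, 0 °C → rt; then THF, 1 M aq HCl, −10 °C
Reagents that add atoms: none
Why: Known sequence of linear silyl dienol ether formation and acid ketonisation (the γ-protonation that fixes ring-fusion hydrogens when dienol ethers or β,γ-enones of octalones and 19-norsteroids are hydrolysed), in which loss of H-5 flattens C5 and the proton should return at this γ-carbon from the α face, anti to the axial methyl groups on C10 and C4, giving the trans-decalin under conditions too mild to enolise C9, any β,γ-enone from C7 protonation draining to 17 through the same dienol.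

Step 9
Reactants: 17 (3S,5R,9S,10S)-3-(tert-butyldimethylsilyloxy)-11-(tert-butyldiphenylsilyloxy)-12-nordrim-6-en-8-one
Product: 18 (3S,5R,9S,10S)-3-(tert-butyldimethylsilyloxy)-11-(tert-butyldiphenylsilyloxy)drima-6,8(12)-diene
Conditions: Zn, CH2Br2, TiCl4 (pre-formed in THF, −40 → 5 °C), CH2Cl2, 0 °C → rt
Reagents that add atoms: dibromomethane, BrCBr
Why: Takai–Lombardo methylenation, in which the non-basic gem-dimetallic reagent adds 1,2 to the hindered enone carbonyl and loses metal oxide, so that C8=C12 forms without the enolisation, C9 epimerisation or β-elimination of the silyloxy group that a basic ylide could provoke.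

Step 10
Reactants: 18 (3S,5R,9S,10S)-3-(tert-butyldimethylsilyloxy)-11-(tert-butyldiphenylsilyloxy)drima-6,8(12)-diene
Product: 19 (3S,5R,9S,10S)-drima-6,8(12)-diene-3,11-diol
Conditions: Bu4NF, THF, 50 °C
Reagents that add atoms: none
Why: Fluoride-driven cleavage of both silyl ethers, with warming needed for the hindered C3 ether beside the gem-dimethyl carbon, while the diene and all four stereocentres are inert to fluoride.

Step 11
Reactants: 19 (3S,5R,9S,10S)-drima-6,8(12)-diene-3,11-diol; 20 umbelliferone
Product: 21 7-{[(3S,5R,9S,10S)-3-hydroxydrima-6,8(12)-dien-11-yl]oxy}coumarin (target)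
Conditions: PPh3, DIAD, THF, 0 °C → rt
Reagents that add atoms: none
Why: Mitsunobu etherification, in which the acidic phenol displaces the oxyphosphonium ion of the primary C11 alcohol by SN2 whereas the equatorial C3 alcohol flanked by the C4 gem-dimethyl group is too hindered to be activated or displaced, so no stereocentre is touched.

Compound list
1 | 5-bromo-2-methylpent-2-ene | CC(C)=CCCBr | starting material
2 | 3-ethoxycyclohex-2-enone | CCOC1=CC(=O)CCC1 | starting material
3 | (4-methylpent-3-enyl)magnesium bromide | CC(C)=CCC[Mg]Br | intermediate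
4 | bromomagnesium 3-ethoxy-1-(4-methylpent-3-enyl)cyclohex-2-en-1-olate (racemic) | CCOC1=CC(CCC=C(C)C)(O[Mg]Br)CCC1 | intermediate
5 | 3-(4-methylpent-3-enyl)cyclohex-2-enone | CC(C)=CCCC1=CC(=O)CCC1 | intermediate
6 | methylmagnesium bromide | C[Mg]Br | starting material
7 | formaldehyde (monomer, cracked from paraformaldehyde) | C=O | starting material
8 | bromomagnesium (3R)-3-methyl-3-(4-methylpent-3-enyl)cyclohex-1-en-1-olate | Br[Mg]OC1=C[C@@](C)(CCC=C(C)C)CCC1 | intermediate
9 | (2S,3R)-2-(hydroxymethyl)-3-methyl-3-(4-methylpent-3-enyl)cyclohexanone (CH2OH cis to CH3) | O=C1CCC[C@](C)(CCC=C(C)C)[C@H]1CO | intermediate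
10 | TBDPS ether of 9 | O=C1CCC[C@](C)(CCC=C(C)C)[C@H]1CO[Si](c2ccccc2)(c2ccccc2)C(C)(C)C | intermediate
11 | kinetic trimethylsilyl enol ether of 10 (C7=C8) | C[Si](C)(C)OC1=CCC[C@](C)(CCC=C(C)C)[C@H]1CO[Si](c2ccccc2)(c2ccccc2)C(C)(C)C | intermediate
12 | (5S,6S)-6-[(tert-butyldiphenylsilyloxy)methyl]-5-methyl-5-(4-methylpent-3-enyl)cyclohex-2-enone | O=C1C=CC[C@](C)(CCC=C(C)C)[C@H]1CO[Si](c2ccccc2)(c2ccccc2)C(C)(C)C | intermediate
13 | (3S)-epoxide of 12 (drimane C3) | O=C1C=CC[C@](C)(CC[C@@H]2OC2(C)C)[C@H]1CO[Si](c3ccccc3)(c3ccccc3)C(C)(C)C | intermediate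
14 | linear C8-O-TBS dienol ether of 13 (C5=C6, C7=C8) | CC(C)(C)[Si](C)(C)OC1=CC=C[C@](C)(CC[C@@H]2OC2(C)C)[C@H]1CO[Si](c3ccccc3)(c3ccccc3)C(C)(C)C | intermediate
15 | (3S,5S,9S,10S)-3-TBSO-11-TBDPSO-12-nordrim-6-en-8-one, 5β-H, cis-decalin | O=C1C=C[C@@H]2C(C)(C)[C@@H](O[Si](C)(C)C(C)(C)C)CC[C@]2(C)[C@H]1CO[Si](c3ccccc3)(c3ccccc3)C(C)(C)C | intermediate
16 | 8-(trimethylsilyloxy)-3-TBSO-11-TBDPSO-12-nordrima-5,7-diene | C[Si](C)(C)OC1=CC=C2C(C)(C)[C@@H](O[Si](C)(C)C(C)(C)C)CC[C@]2(C)[C@H]1CO[Si](c3ccccc3)(c3ccccc3)C(C)(C)C | intermediate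
17 | (3S,5R,9S,10S)-3-TBSO-11-TBDPSO-12-nordrim-6-en-8-one, 5α-H, trans-decalin | O=C1C=C[C@H]2C(C)(C)[C@@H](O[Si](C)(C)C(C)(C)C)CC[C@]2(C)[C@H]1CO[Si](c3ccccc3)(c3ccccc3)C(C)(C)C | intermediate
18 | (3S,5R,9S,10S)-3-TBSO-11-TBDPSO-drima-6,8(12)-diene | C=C1C=C[C@H]2C(C)(C)[C@@H](O[Si](C)(C)C(C)(C)C)CC[C@]2(C)[C@H]1CO[Si](c3ccccc3)(c3ccccc3)C(C)(C)C | intermediate
19 | (3S,5R,9S,10S)-drima-6,8(12)-diene-3,11-diol | C=C1C=C[C@H]2C(C)(C)[C@@H](O)CC[C@]2(C)[C@H]1CO | intermediate
20 | umbelliferone (7-hydroxycoumarin) | O=c1ccc2ccc(O)cc2o1 | starting material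
21 | 7-{[(3S,5R,9S,10S)-3-hydroxydrima-6,8(12)-dien-11-yl]oxy}coumarin | C=C1C=C[C@H]2C(C)(C)[C@@H](O)CC[C@]2(C)[C@H]1COc1ccc2ccc(=O)oc2c1 | target

Total step count: 11. Longest linear sequence: 11 steps (1 or 2 to 21).

Steps most likely to fail

1. Step 7.
- Risk: in the only geometrically accessible (cis) closure the C3–O bond of the (S)-epoxide cannot lie equatorial and anti-periplanar in a chair. Ionisation may therefore run ahead of C4–C5 bond formation, so that a 1,2-hydride shift to the C3 ketone or proton loss to an allylic silyl ether competes.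
- Fallback (known chemistry): it sets out from 12 and rejoins the route at 18.
- MeLi/CeCl3 (THF, −78 °C) adds 1,2 to give the tertiary allylic alcohol F1.
- [C5H5NH][CrO3Cl] (pyridinium chlorochromate) effects the Babler–Dauben oxidative transposition to the 8-methyl-7-en-6-one F2, in which C5 is an ordinary α′-carbon.
- Shi epoxidation as in step 5 gives the epoxy enone F3.
- LiN(iPr)2/TBSCl gives the kinetic cross-conjugated silyl enol ether F4 (C5=C6).
- Catalytic TBSOTf with 2,6-di-tert-butyl-4-methylpyridine closes ring A in the established enol-silane-terminated mode to the 5β-H bicyclic ketone F5.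
- K2CO3/MeOH epimerises the now α-carbonyl C5 to the trans-fused ketone F6.
- Luche reduction (NaBH4, CeCl3) from the α face gives the 6β-allylic alcohol F7.
- 2,4-Dinitrobenzenesulfenyl chloride/Et3N converts F7 into the allylic sulfenate F8, which undergoes a suprafacial [2,3] shift to the 8β-sulfoxide F9.
- Thermal syn elimination of F9 can use only a C12 hydrogen, because H-9 lies on the α face, and delivers 18.

2. Step 8.
- Risk: deprotonation at the hindered ring-fusion C5–H may lose out to silylation toward C9, or protonation of the dienol ether may occur at C7 or with poor facial selectivity.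
- Fallback: it sets out from 15 and rejoins at 17, replacing kinetic by thermodynamic control at C5.
- Catalytic anhydrous 4-toluenesulfonic acid in toluene at 70 °C equilibrates C5 through the free linear dienol toward the trans-decalin, which is expected to be the more stable.
- The acid also lets C9 drift, so 17 is expected together with its 9β-H epimer F10.
- The mixture is deprotonated at C9 with LiN(iPr)2 (THF, −78 °C) to the common cross-conjugated lithium dienolate F11.
- A cold acetic acid quench follows, the proton entering from the α face anti to the axial C10 methyl, which returns 17.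

3. Step 2.
- Risk: poor facial selectivity at C9 in the capture of formaldehyde, since the enolate faces differ only by CH3 against CH2R, together with partial dehydration of the aldol.
- Fallback: it sets out from 5 and rejoins at 9.
- The same copper-catalysed methyl addition is run, but enolate 8 is silylated with Me3SiCl and isolated as the trimethylsilyl enol ether F12.
- A Mukaiyama-type hydroxymethylation with aqueous formaldehyde under Sc(OTf)3 and a chiral 2,2′-bipyridine diol then lets the catalyst, not the substrate, choose the face at C9.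

Further compounds
F1 | step 7 | 1,2-methyl adduct of 12, tertiary allylic alcohol (C8 epimers) | CC1(O)C=CC[C@](C)(CCC=C(C)C)[C@H]1CO[Si](c2ccccc2)(c2ccccc2)C(C)(C)C
F2 | step 7 | transposed monocyclic enone (C6 ketone, C7=C8, 8-methyl; C9 and C10 as in 12) | CC1=CC(=O)C[C@](C)(CCC=C(C)C)[C@H]1CO[Si](c2ccccc2)(c2ccccc2)C(C)(C)C
F3 | step 7 | (3S)-epoxide of F2 | CC1=CC(=O)C[C@](C)(CC[C@@H]2OC2(C)C)[C@H]1CO[Si](c3ccccc3)(c3ccccc3)C(C)(C)C
F4 | step 7 | cross-conjugated C6-O-TBS enol ether of F3 (C5=C6) | CC1=CC(O[Si](C)(C)C(C)(C)C)=C[C@](C)(CC[C@@H]2OC2(C)C)[C@H]1CO[Si](c3ccccc3)(c3ccccc3)C(C)(C)C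
F5 | step 7 | 3β-TBSO-11-TBDPSO-5β-drim-7-en-6-one | CC1=CC(=O)[C@@H]2C(C)(C)[C@@H](O[Si](C)(C)C(C)(C)C)CC[C@]2(C)[C@H]1CO[Si](c3ccccc3)(c3ccccc3)C(C)(C)C
F6 | step 7 | 3β-TBSO-11-TBDPSO-5α-drim-7-en-6-one | CC1=CC(=O)[C@H]2C(C)(C)[C@@H](O[Si](C)(C)C(C)(C)C)CC[C@]2(C)[C@H]1CO[Si](c3ccccc3)(c3ccccc3)C(C)(C)C
F7 | step 7 | 3β-TBSO-11-TBDPSO-drim-7-en-6β-ol | CC1=C[C@@H](O)[C@H]2C(C)(C)[C@@H](O[Si](C)(C)C(C)(C)C)CC[C@]2(C)[C@H]1CO[Si](c3ccccc3)(c3ccccc3)C(C)(C)C
F8 | step 7 | 6β-(2,4-dinitrobenzenesulfenate) of F7 | CC1=C[C@@H](OSc4ccc(cc4[N+](=O)[O-])[N+](=O)[O-])[C@H]2C(C)(C)[C@@H](O[Si](C)(C)C(C)(C)C)CC[C@]2(C)[C@H]1CO[Si](c3ccccc3)(c3ccccc3)C(C)(C)C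
F9 | step 7 | 8β-(2,4-dinitrophenylsulfinyl)-3β-TBSO-11-TBDPSO-drim-6-ene | C[C@]1(S(=O)c4ccc(cc4[N+](=O)[O-])[N+](=O)[O-])C=C[C@H]2C(C)(C)[C@@H](O[Si](C)(C)C(C)(C)C)CC[C@]2(C)[C@H]1CO[Si](c3ccccc3)(c3ccccc3)C(C)(C)C
F10 | step 8 | C9 epimer of 17 (9β-H) | O=C1C=C[C@H]2C(C)(C)[C@@H](O[Si](C)(C)C(C)(C)C)CC[C@]2(C)[C@@H]1CO[Si](c3ccccc3)(c3ccccc3)C(C)(C)C
F11 | step 8 | cross-conjugated lithium dienolate of 17 (C8=C9, C6=C7) | [Li]OC=1C=C[C@H]2C(C)(C)[C@@H](O[Si](C)(C)C(C)(C)C)CC[C@]2(C)C=1CO[Si](c3ccccc3)(c3ccccc3)C(C)(C)C
F12 | step 2 | (3R)-3-methyl-3-(4-methylpent-3-enyl)-1-(trimethylsilyloxy)cyclohex-1-ene | C[Si](C)(C)OC1=C[C@@](C)(CCC=C(C)C)CCC1
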